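**Plan**

- Retrosynthesis: remove the benzyl groups; open flavan A at O1–C2 (aryl ketone plus phenol); open the tropolone at C6–C7 and C8–C9 (carbonyl ylide of an ortho-formyl diazo ketone plus a terminal ynone); open the benzo ring at C1–C9a and C4–C4a (Diels–Alder); open flavan B at O1–C2.
- Enabling feature: the benzo ring of the benzotropolone carries flavan B on C2 next to the C3 and C4 oxygens. C1, C2, C3 and C4 are therefore the CH2, chromanyl-bearing, benzyloxy-bearing and ketene-acetal carbons of a 1,1,2-trioxygenated butadiene; C4a/C9a with the C5 acyl and C9 formyl carbons are an acetyl alkyne carrying an acetal.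
- Forward: one aryl lactate serves both chromans. The pyran ring of flavan B closes first, then the benzo ring, then the oxygen-bridged seven-membered ring, which acid opens to the tropolone; the pyran ring of flavan A closes last, followed by hydrogenolysis.
- Stereochemistry: both C3 centres come from methyl (R)-glycidate. C2 of flavan B comes from a chelation-controlled Grignard addition followed by Mitsunobu inversion (2,3-trans). C2 of flavan A comes from hydride delivery anti to the 3-galloyloxy group (2,3-cis).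

Key step: step 15

Remark: compounds 1, 3, 15, 23 and 34 are taken as purchasable, and the benzotropolone is drawn throughout as its 5-oxo-6-hydroxy tautomer.

**Route**

Step 1
Reactants: 1 3,5-bis(benzyloxy)phenol
Product: 2 1,3-bis(benzyloxy)-5-(methoxymethoxy)benzene
Conditions: MOMCl, i-Pr2NEt, CH2Cl2, 0 → 25 °C
Reagents that add atoms: chloromethyl methyl ether, COCCl
Why: Williamson-type O-alkylation of the only acidic group gives the methoxymethyl (MOM) ether, which later directs ortho-metalation and is removable by acid without touching benzyl ethers.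

Step 2
Reactants: 2 MOM-protected phenol; 3 methyl (2R)-oxirane-2-carboxylate
Product: 6 methyl (2R)-3-[2,4-bis(benzyloxy)-6-(methoxymethoxy)phenyl]-2-hydroxypropanoate, via aryllithium 4 (not isolated), via arylmagnesium bromide 5 (not isolated)
Conditions: n-BuLi, THF, 0 °C; MgBr2·OEt2; CuI (10 mol %), 3, −40 → −20 °C; then H2O
Reagents that add atoms: none
Why: MOM-directed ortho-lithiation places the metal between the MOM and benzyl ethers (the two ortho sites are equivalent), and the derived Grignard reagent opens the glycidate by CuI-catalysed SN2 attack at the unsubstituted epoxide carbon, so the stereocentre of 3 is untouched and becomes the (R)-carbinol that will be C3 of both chromans.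

Step 3
Reactants: 6 aryl lactate methyl ester
Product: 7 (2R)-3-[2,4-bis(benzyloxy)-6-(methoxymethoxy)phenyl]-2-hydroxy-N-methoxy-N-methylpropanamide
Conditions: MeNH(OMe)·HCl, i-PrMgCl, THF, −20 → 0 °C; then H2O
Reagents that add atoms: N,O-dimethylhydroxylamine hydrochloride, CNOC.Cl
Why: Weinreb amidation by acyl substitution with the chloromagnesium amide formed in the flask (the free hydroxyl is only deprotonated) gives the branching intermediate, whose amide can be reduced to an aldehyde or turned into a ketone.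

Step 4
Reactants: 7 hydroxy Weinreb amide
Product: 8 (2R)-2-(benzyloxy)-3-[2,4-bis(benzyloxy)-6-(methoxymethoxy)phenyl]-N-methoxy-N-methylpropanamide
Conditions: NaH, BnBr, n-Bu4NI (cat.), THF, 0 → 25 °C
Reagents that add atoms: benzyl bromide, BrCc1ccccc1
Why: Williamson etherification of the sodium alkoxide installs the benzyl ether that will chelate magnesium in step 6 and is removed only in the final hydrogenolysis; the amide α-hydrogen is too weakly acidic for racemisation at this temperature.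

Step 5
Reactants: 8 benzyloxy Weinreb amide
Product: 9 (2R)-2-(benzyloxy)-3-[2,4-bis(benzyloxy)-6-(methoxymethoxy)phenyl]propanal
Conditions: i-Bu2AlH, THF, −78 °C; aqueous work-up
Reagents that add atoms: none
Why: Hydride reduction of an N-methoxy-N-methylamide stops at the aldehyde oxidation level because the chelated adduct survives until work-up, and at −78 °C the α-benzyloxy stereocentre should stay intact.

Step 6
Reactants: 9 α-benzyloxy aldehyde
Product: 10 (3S,4R)-4-(benzyloxy)-5-[2,4-bis(benzyloxy)-6-(methoxymethoxy)phenyl]-2-ethoxypent-1-en-3-ol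
Conditions: ethyl vinyl ether, t-BuLi, THF, −78 → 0 °C; MgBr2·OEt2; then 9, CH2Cl2, −78 °C; then H2O
Reagents that add atoms: ethyl vinyl ether, C=COCC
Why: Chelation-controlled (Cram-chelate) Grignard addition: magnesium bridges the aldehyde and α-benzyloxy oxygens, and the 1-ethoxyvinyl nucleophile (a masked acetyl anion) attacks from the face of the small hydrogen substituent, which sets the new carbinol centre 3,4-syn (3S).

Step 7
Reactants: 10 syn enol ether alcohol
Product: 11 (3S,4R)-4-(benzyloxy)-5-[2,4-bis(benzyloxy)-6-hydroxyphenyl]-3-hydroxypentan-2-one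
Conditions: 2 M aq HCl, THF, 40 °C
Reagents that add atoms: water, O
Why: Aqueous acid hydrolyses the enol ether to the methyl ketone and the MOM acetal to the phenol in one operation, both being acetal-type hydrolyses that leave benzyl ethers alone.

Step 8
Reactants: 11 hydroxy ketone phenol
Product: 12 1-[(2R,3R)-3,5,7-tris(benzyloxy)chroman-2-yl]ethan-1-one (2,3-trans)
Conditions: PPh3, i-PrO2CN=NCO2i-Pr, THF, 0 → 25 °C
Reagents that add atoms: none
Why: Intramolecular Mitsunobu etherification closes the pyran ring by 6-exo-tet SN2 attack of the phenol on the activated carbinol carbon next to the ketone, and the inversion converts the 3,4-syn alcohol into the 2,3-trans chroman of flavan B.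

Step 9
Reactants: 12 chromanyl methyl ketone
Product: 14 1-[(2R,3R)-3,5,7-tris(benzyloxy)chroman-2-yl]ethenyl trifluoromethanesulfonate, via potassium enolate 13 (not isolated)
Conditions: KN(SiMe3)2, THF, −78 °C; PhNTf2, −78 → 0 °C
Reagents that add atoms: N-phenylbis(trifluoromethanesulfonimide), O=S(=O)(N(c1ccccc1)S(=O)(=O)C(F)(F)F)C(F)(F)F
Why: Kinetic deprotonation of the methyl group (the hindered, oxygen-bearing C2–H reacts much more slowly) and O-sulfonylation of the enolate give the terminal enol triflate, a standard enol triflate synthesis.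

Step 10
Reactants: 14 enol triflate; 15 ethyl glyoxylate
Product: 17 ethyl 2-hydroxy-3-[(2S,3R)-3,5,7-tris(benzyloxy)chroman-2-yl]but-3-enoate (both epimers at the carbinol carbon), via alkenylchromium dichloride 16 (not isolated)
Conditions: CrCl2, NiCl2 (cat.), DMF, 25 °C; aqueous work-up
Reagents that add atoms: none
Why: Nozaki–Hiyama–Kishi coupling: nickel-catalysed activation of the triflate and transfer to chromium give 16, which adds only to the aldehyde of 15 and tolerates ester, ethers and the allylic aryl ether; the new carbinol centre forms without control, which is harmless because it becomes sp2 in step 13.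

Step 11
Reactants: 17 allylic hydroxy ester
Product: 18 ethyl 2-(benzyloxy)-3-[(2S,3R)-3,5,7-tris(benzyloxy)chroman-2-yl]but-3-enoate
Conditions: BnBr, Ag2O, CH2Cl2, 25 °C, dark
Reagents that add atoms: benzyl bromide, BrCc1ccccc1
Why: Ag2O-mediated O-benzylation (a Williamson variant without strong base) caps the hydroxyl without moving the double bond and supplies the future C3 benzyl ether of the benzo ring.

Step 12
Reactants: 18 benzyloxy ester
Product: 19 2-(benzyloxy)-3-[(2S,3R)-3,5,7-tris(benzyloxy)chroman-2-yl]but-3-enoic acid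
Conditions: LiOH, THF/H2O, 0 → 25 °C; then 1 M HCl
Reagents that add atoms: lithium hydroxide, [Li+].[OH-]
Why: Mild saponification of the unhindered ethyl ester gives the acid needed for a bis(silyl) ketene acetal, so that silanol is the only group that can leave on aromatisation.

Step 13
Reactants: 19 benzyloxy butenoic acid
Product: 22 2-(benzyloxy)-1,1-bis(trimethylsilyloxy)-3-[(2S,3R)-3,5,7-tris(benzyloxy)chroman-2-yl]buta-1,3-diene, via trimethylsilyl ester 20 (not isolated), via lithium dienolate 21 (not isolated)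
Conditions: Me3SiCl, Et3N, THF, 0 °C; then LiN(i-Pr)2, −78 °C; Me3SiCl, −78 → 25 °C; used crude
Reagents that add atoms: chlorotrimethylsilane, C[Si](C)(C)Cl
Why: Silyl ester formation followed by α-deprotonation and O-silylation of the dienolate is the standard synthesis of 1,1-bis(trimethylsilyloxy)-1,3-dienes; the α-carbon (activated by ester and vinyl group) is the only acidic site, and its uncontrolled stereocentre disappears.

Step 14
Reactants: 23 3,3-diethoxyprop-1-yne
Product: 25 5,5-diethoxypent-3-yn-2-one, via lithium acetylide 24 (not isolated)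
Conditions: n-BuLi, THF, −78 °C; MeC(O)N(OMe)Me, −78 → 0 °C; then H2O
Reagents that add atoms: N-methoxy-N-methylacetamide, CON(C)C(C)=O
Why: Acylation of the lithium acetylide with a Weinreb amide (Weinreb ketone synthesis) gives the ynone without over-addition, and the acetal is inert to base.

Step 15
Reactants: 22 bis(silyl) ketene acetal diene; 25 5,5-diethoxypent-3-yn-2-one
Product: 28 1-{3-(benzyloxy)-6-(diethoxymethyl)-2-hydroxy-4-[(2S,3R)-3,5,7-tris(benzyloxy)chroman-2-yl]phenyl}ethan-1-one, via cyclohexadiene cycloadduct 26 (not isolated), via aryl silyl ether 27 (not isolated)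
Conditions: toluene, 25 → 60 °C; then THF/H2O, 25 °C
Reagents that add atoms: none
Why: The electron-rich diene 22 adds to ynone 25 in a concerted but strongly asynchronous [4+2] cycloaddition: its unsubstituted CH2 terminus bonds to the acetal-bearing β-carbon of the ynone (future C9a) and the ketene-acetal carbon closes onto the acyl-bearing α-carbon (future C4a), forming C1–C9a and C4–C4a. The closest known reaction type is the Diels–Alder benzannulation of 1,1-bis(silyloxy)- and 1,1-dialkoxy-1,3-dienes with alkynones and alkynoates, which gives salicyl ketones and salicylates after loss of silanol or alcohol. The six-membered carbocycle is closed by this intermolecular [4+2] cycloaddition to cyclohexa-1,4-diene 26, which aromatises by 1,4-elimination of Me3SiOH to 27, and mild hydrolysis frees the hydrogen-bonded phenol 28. No stereocentre is created, and the two chroman stereocentres sit on an internal diene carbon as spectators. The step needs regioselectivity, which the matched polarisation of the 1,1-dioxygenated diene and the acetyl acceptor should secure, and chemoselectivity, which follows because acetal and benzyl ethers are inert under neutral thermal conditions. The acetyl group is both the activating group and the methyl ketone needed later for diazo transfer.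

Step 16
Reactants: 28 hydroxy acetophenone
Product: 29 1-{2,3-bis(benzyloxy)-6-(diethoxymethyl)-4-[(2S,3R)-3,5,7-tris(benzyloxy)chroman-2-yl]phenyl}ethan-1-one
Conditions: BnBr, K2CO3, n-Bu4NI (cat.), DMF, 50 °C
Reagents that add atoms: benzyl bromide, BrCc1ccccc1
Why: Williamson benzylation of the hydrogen-bonded phenol protects the C4 oxygen before enolate and carbenoid chemistry, and no other acidic group competes.

Step 17
Reactants: 29 benzyl-protected acetophenone
Product: 32 1-{2,3-bis(benzyloxy)-6-(diethoxymethyl)-4-[(2S,3R)-3,5,7-tris(benzyloxy)chroman-2-yl]phenyl}-2-diazoethan-1-one, via lithium enolate 30 (not isolated), via trifluoromethyl diketone 31 (not isolated)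
Conditions: LiN(SiMe3)2, THF, −78 °C; CF3CO2CH2CF3; then MeSO2N3, Et3N, H2O, MeCN, 25 °C
Reagents that add atoms: methanesulfonyl azide, CS(=O)(=O)N=[N+]=[N-]
Why: Regitz-type detrifluoroacetylative diazo transfer: the methyl ketone enolate is trifluoroacetylated and the activated diketone takes the diazo group from the sulfonyl azide with loss of the trifluoroacetyl group, under conditions that leave the acetal and benzyl ethers untouched.

Step 18
Reactants: 32 diazo ketone acetal
Product: 33 3,4-bis(benzyloxy)-2-(diazoacetyl)-5-[(2S,3R)-3,5,7-tris(benzyloxy)chroman-2-yl]benzaldehyde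
Conditions: PPTS (cat.), acetone/H2O, 25 °C
Reagents that add atoms: water, O
Why: Acid-catalysed hydrolysis of the aryl diethyl acetal should proceed under buffered pyridinium catalysis far faster than protonolysis of the acceptor-stabilised diazo ketone, so the aldehyde is unveiled next to the intact diazoacetyl group.

Step 19
Reactants: 7 hydroxy Weinreb amide; 34 3,4,5-tris(benzyloxy)benzoic acid
Product: 35 (2R)-3-[2,4-bis(benzyloxy)-6-(methoxymethoxy)phenyl]-1-[methoxy(methyl)amino]-1-oxopropan-2-yl 3,4,5-tris(benzyloxy)benzoate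
Conditions: DCC, DMAP (cat.), CH2Cl2, 0 → 25 °C
Reagents that add atoms: none
Why: Steglich esterification attaches the galloyl unit to the secondary alcohol before the ketone is made, so that no late acylation in the presence of the tropolone hydroxyl is needed.

Step 20
Reactants: 35 galloylated Weinreb amide
Product: 36 (2R)-1-[2,4-bis(benzyloxy)-6-(methoxymethoxy)phenyl]-3-oxopent-4-yn-2-yl 3,4,5-tris(benzyloxy)benzoate
Conditions: HC≡CMgBr, THF, −20 → 0 °C; then H2O
Reagents that add atoms: ethynylmagnesium bromide, C#C[Mg]Br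
Why: Weinreb ketone synthesis: the weakly nucleophilic alkynyl Grignard reagent adds to the chelating N-methoxy-N-methylamide, which is far more electrophilic than the electron-rich trialkoxybenzoate, and the ynone is released only on work-up, so the (R)-centre is carried over unchanged.

Step 21
Reactants: 33 formyl diazo ketone; 36 galloyloxy ynone
Product: 38 (2R)-1-[2,4-bis(benzyloxy)-6-(methoxymethoxy)phenyl]-3-{3,4-bis(benzyloxy)-5-oxo-2-[(2S,3R)-3,5,7-tris(benzyloxy)chroman-2-yl]-6,9-dihydro-5H-6,9-epoxybenzo[7]annulen-8-yl}-3-oxopropan-2-yl 3,4,5-tris(benzyloxy)benzoate (both bridgehead diastereomers), via carbonyl ylide 37 (not isolated)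
Conditions: Rh2(OAc)4 (2 mol %), CH2Cl2, 25 °C, slow addition of 33 to 36 and the catalyst
Reagents that add atoms: none
Why: Dirhodium tetraacetate turns the diazo ketone into a carbenoid that is captured by the neighbouring aldehyde oxygen (six-membered ring) to give the 2-benzopyrylium-4-olate 37, a carbonyl ylide whose 1,3-dipolar cycloaddition to the ynone builds the seven-membered carbocycle, with the ylide carbon next to the ketone bonding to the unsubstituted alkyne terminus so that the side chain sits on C8; the two bridgehead stereocentres form without control and are erased in step 22.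

Step 22
Reactants: 38 oxygen-bridged cycloadduct
Product: 39 (2R)-1-[2,4-bis(benzyloxy)-6-hydroxyphenyl]-3-{3,4-bis(benzyloxy)-6-hydroxy-5-oxo-2-[(2S,3R)-3,5,7-tris(benzyloxy)chroman-2-yl]-5H-benzo[7]annulen-8-yl}-3-oxopropan-2-yl 3,4,5-tris(benzyloxy)benzoate
Conditions: CF3CO2H, CH2Cl2, 0 °C; aqueous work-up
Reagents that add atoms: none
Why: Acid-promoted ring opening of the oxygen-bridged cycloadduct: ionisation of the benzylic C9–O bond (helped by the para benzyloxy group on C3) and loss of the C6 proton give the aromatic tropolone, the usual way of unveiling tropolones from oxidopyrylium-type cycloadducts, while the same acid cleaves the MOM acetal; the α-acyloxy ketone should be configurationally stable to brief cold acid.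

Step 23
Reactants: 39 tropolone keto phenol
Product: 41 (2R,3R)-5,7-bis(benzyloxy)-2-{3,4-bis(benzyloxy)-6-hydroxy-5-oxo-2-[(2S,3R)-3,5,7-tris(benzyloxy)chroman-2-yl]-5H-benzo[7]annulen-8-yl}chroman-3-yl 3,4,5-tris(benzyloxy)benzoate, via cyclic hemiketal 40 (not isolated)
Conditions: Et3SiH, BF3·OEt2, CH2Cl2, −40 → 0 °C
Reagents that add atoms: none
Why: Reductive etherification (ionic hydrogenation of hemiketal 40): BF3·OEt2 ionises the hemiketal to an oxocarbenium ion that is shielded on one face by the neighbouring 3-galloyloxy group (acyloxy participation, the substituent sitting pseudoaxial to avoid allylic strain with the C2 aryl group), so Et3SiH delivers hydride anti to it and sets C2 as 2,3-cis (2R); the hemiketal centre of 40 is of no consequence.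

Step 24
Reactants: 41 deca-O-benzyl precursor
Product: 42 (2R,3R)-5,7-dihydroxy-2-{3,4,6-trihydroxy-5-oxo-2-[(2S,3R)-3,5,7-trihydroxychroman-2-yl]-5H-benzo[7]annulen-8-yl}chroman-3-yl 3,4,5-trihydroxybenzoate
Conditions: H2 (1 atm), Pd(OH)2/C, THF/MeOH, 25 °C
Reagents that add atoms: none
Why: Hydrogenolysis of the ten benzyl ethers at atmospheric pressure, the standard last step for galloylated flavan-3-ols, should leave the ester, both chroman C–O bonds and the tropolone intact.

**Compound list**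

1 | 3,5-bis(benzyloxy)phenol | Oc1cc(OCc2ccccc2)cc(OCc2ccccc2)c1 | starting material
2 | 1,3-bis(benzyloxy)-5-(methoxymethoxy)benzene | COCOc1cc(OCc2ccccc2)cc(OCc2ccccc2)c1 | intermediate
3 | methyl (2R)-oxirane-2-carboxylate | COC(=O)[C@H]1CO1 | starting material
4 | [2,4-bis(benzyloxy)-6-(methoxymethoxy)phenyl]lithium | [Li]c1c(OCOC)cc(OCc2ccccc2)cc1OCc1ccccc1 | intermediate
5 | [2,4-bis(benzyloxy)-6-(methoxymethoxy)phenyl]magnesium bromide | Br[Mg]c1c(OCOC)cc(OCc2ccccc2)cc1OCc1ccccc1 | intermediate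
6 | methyl (2R)-3-[2,4-bis(benzyloxy)-6-(methoxymethoxy)phenyl]-2-hydroxypropanoate | COC(=O)[C@H](O)Cc1c(OCOC)cc(OCc2ccccc2)cc1OCc1ccccc1 | intermediate
7 | (2R)-3-[2,4-bis(benzyloxy)-6-(methoxymethoxy)phenyl]-2-hydroxy-N-methoxy-N-methylpropanamide | CON(C)C(=O)[C@H](O)Cc1c(OCOC)cc(OCc2ccccc2)cc1OCc1ccccc1 | intermediate
8 | (2R)-2-(benzyloxy)-3-[2,4-bis(benzyloxy)-6-(methoxymethoxy)phenyl]-N-methoxy-N-methylpropanamide | CON(C)C(=O)[C@H](OCc1ccccc1)Cc1c(OCOC)cc(OCc2ccccc2)cc1OCc1ccccc1 | intermediate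
9 | (2R)-2-(benzyloxy)-3-[2,4-bis(benzyloxy)-6-(methoxymethoxy)phenyl]propanal | O=C[C@H](OCc1ccccc1)Cc1c(OCOC)cc(OCc2ccccc2)cc1OCc1ccccc1 | intermediate
10 | (3S,4R)-4-(benzyloxy)-5-[2,4-bis(benzyloxy)-6-(methoxymethoxy)phenyl]-2-ethoxypent-1-en-3-ol (3,4-syn) | CCOC(=C)[C@@H](O)[C@H](OCc1ccccc1)Cc1c(OCOC)cc(OCc2ccccc2)cc1OCc1ccccc1 | intermediate
11 | (3S,4R)-4-(benzyloxy)-5-[2,4-bis(benzyloxy)-6-hydroxyphenyl]-3-hydroxypentan-2-one | CC(=O)[C@@H](O)[C@H](OCc1ccccc1)Cc1c(O)cc(OCc2ccccc2)cc1OCc1ccccc1 | intermediate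
12 | 1-[(2R,3R)-3,5,7-tris(benzyloxy)chroman-2-yl]ethan-1-one (2,3-trans) | CC(=O)[C@@H]1Oc2cc(OCc3ccccc3)cc(OCc3ccccc3)c2C[C@H]1OCc1ccccc1 | intermediate
13 | potassium 1-[(2R,3R)-3,5,7-tris(benzyloxy)chroman-2-yl]ethen-1-olate | [K]OC(=C)[C@@H]1Oc2cc(OCc3ccccc3)cc(OCc3ccccc3)c2C[C@H]1OCc1ccccc1 | intermediate
14 | 1-[(2R,3R)-3,5,7-tris(benzyloxy)chroman-2-yl]ethenyl trifluoromethanesulfonate | C=C(OS(=O)(=O)C(F)(F)F)[C@@H]1Oc2cc(OCc3ccccc3)cc(OCc3ccccc3)c2C[C@H]1OCc1ccccc1 | intermediate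
15 | ethyl glyoxylate | CCOC(=O)C=O | starting material
16 | {1-[(2R,3R)-3,5,7-tris(benzyloxy)chroman-2-yl]ethenyl}chromium dichloride | C=C([Cr](Cl)Cl)[C@@H]1Oc2cc(OCc3ccccc3)cc(OCc3ccccc3)c2C[C@H]1OCc1ccccc1 | intermediate
17 | ethyl 2-hydroxy-3-[(2S,3R)-3,5,7-tris(benzyloxy)chroman-2-yl]but-3-enoate (both epimers at the carbinol carbon) | CCOC(=O)C(O)C(=C)[C@@H]1Oc2cc(OCc3ccccc3)cc(OCc3ccccc3)c2C[C@H]1OCc1ccccc1 | intermediate
18 | ethyl 2-(benzyloxy)-3-[(2S,3R)-3,5,7-tris(benzyloxy)chroman-2-yl]but-3-enoate | CCOC(=O)C(OCc1ccccc1)C(=C)[C@@H]1Oc2cc(OCc3ccccc3)cc(OCc3ccccc3)c2C[C@H]1OCc1ccccc1 | intermediate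
19 | 2-(benzyloxy)-3-[(2S,3R)-3,5,7-tris(benzyloxy)chroman-2-yl]but-3-enoic acid | OC(=O)C(OCc1ccccc1)C(=C)[C@@H]1Oc2cc(OCc3ccccc3)cc(OCc3ccccc3)c2C[C@H]1OCc1ccccc1 | intermediate
20 | trimethylsilyl 2-(benzyloxy)-3-[(2S,3R)-3,5,7-tris(benzyloxy)chroman-2-yl]but-3-enoate | C[Si](C)(C)OC(=O)C(OCc1ccccc1)C(=C)[C@@H]1Oc2cc(OCc3ccccc3)cc(OCc3ccccc3)c2C[C@H]1OCc1ccccc1 | intermediate
21 | lithium 2-(benzyloxy)-1-(trimethylsilyloxy)-3-[(2S,3R)-3,5,7-tris(benzyloxy)chroman-2-yl]buta-1,3-dien-1-olate | [Li]OC(O[Si](C)(C)C)=C(OCc1ccccc1)C(=C)[C@@H]1Oc2cc(OCc3ccccc3)cc(OCc3ccccc3)c2C[C@H]1OCc1ccccc1 | intermediate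
22 | 2-(benzyloxy)-1,1-bis(trimethylsilyloxy)-3-[(2S,3R)-3,5,7-tris(benzyloxy)chroman-2-yl]buta-1,3-diene | C=C([C@@H]1Oc2cc(OCc3ccccc3)cc(OCc3ccccc3)c2C[C@H]1OCc1ccccc1)C(OCc1ccccc1)=C(O[Si](C)(C)C)O[Si](C)(C)C | intermediate
23 | 3,3-diethoxyprop-1-yne | C#CC(OCC)OCC | starting material
24 | (3,3-diethoxyprop-1-yn-1-yl)lithium | [Li]C#CC(OCC)OCC | intermediate
25 | 5,5-diethoxypent-3-yn-2-one | CC(=O)C#CC(OCC)OCC | intermediate
26 | 1-{5-(benzyloxy)-2-(diethoxymethyl)-4-[(2S,3R)-3,5,7-tris(benzyloxy)chroman-2-yl]-6,6-bis(trimethylsilyloxy)cyclohexa-1,4-dien-1-yl}ethan-1-one | CC(=O)C1=C(C(OCC)OCC)CC([C@@H]2Oc3cc(OCc4ccccc4)cc(OCc4ccccc4)c3C[C@H]2OCc2ccccc2)=C(OCc2ccccc2)C1(O[Si](C)(C)C)O[Si](C)(C)C | intermediate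
27 | 1-{3-(benzyloxy)-6-(diethoxymethyl)-4-[(2S,3R)-3,5,7-tris(benzyloxy)chroman-2-yl]-2-(trimethylsilyloxy)phenyl}ethan-1-one | CC(=O)c1c(C(OCC)OCC)cc([C@@H]2Oc3cc(OCc4ccccc4)cc(OCc4ccccc4)c3C[C@H]2OCc2ccccc2)c(OCc2ccccc2)c1O[Si](C)(C)C | intermediate
28 | 1-{3-(benzyloxy)-6-(diethoxymethyl)-2-hydroxy-4-[(2S,3R)-3,5,7-tris(benzyloxy)chroman-2-yl]phenyl}ethan-1-one | CC(=O)c1c(C(OCC)OCC)cc([C@@H]2Oc3cc(OCc4ccccc4)cc(OCc4ccccc4)c3C[C@H]2OCc2ccccc2)c(OCc2ccccc2)c1O | intermediate
29 | 1-{2,3-bis(benzyloxy)-6-(diethoxymethyl)-4-[(2S,3R)-3,5,7-tris(benzyloxy)chroman-2-yl]phenyl}ethan-1-one | CC(=O)c1c(C(OCC)OCC)cc([C@@H]2Oc3cc(OCc4ccccc4)cc(OCc4ccccc4)c3C[C@H]2OCc2ccccc2)c(OCc2ccccc2)c1OCc1ccccc1 | intermediate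
30 | lithium 1-{2,3-bis(benzyloxy)-6-(diethoxymethyl)-4-[(2S,3R)-3,5,7-tris(benzyloxy)chroman-2-yl]phenyl}ethen-1-olate | [Li]OC(=C)c1c(C(OCC)OCC)cc([C@@H]2Oc3cc(OCc4ccccc4)cc(OCc4ccccc4)c3C[C@H]2OCc2ccccc2)c(OCc2ccccc2)c1OCc1ccccc1 | intermediate
31 | 1-{2,3-bis(benzyloxy)-6-(diethoxymethyl)-4-[(2S,3R)-3,5,7-tris(benzyloxy)chroman-2-yl]phenyl}-4,4,4-trifluorobutane-1,3-dione | O=C(CC(=O)c1c(C(OCC)OCC)cc([C@@H]2Oc3cc(OCc4ccccc4)cc(OCc4ccccc4)c3C[C@H]2OCc2ccccc2)c(OCc2ccccc2)c1OCc1ccccc1)C(F)(F)F | intermediate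
32 | 1-{2,3-bis(benzyloxy)-6-(diethoxymethyl)-4-[(2S,3R)-3,5,7-tris(benzyloxy)chroman-2-yl]phenyl}-2-diazoethan-1-one | [N-]=[N+]=CC(=O)c1c(C(OCC)OCC)cc([C@@H]2Oc3cc(OCc4ccccc4)cc(OCc4ccccc4)c3C[C@H]2OCc2ccccc2)c(OCc2ccccc2)c1OCc1ccccc1 | intermediate
33 | 3,4-bis(benzyloxy)-2-(diazoacetyl)-5-[(2S,3R)-3,5,7-tris(benzyloxy)chroman-2-yl]benzaldehyde | [N-]=[N+]=CC(=O)c1c(C=O)cc([C@@H]2Oc3cc(OCc4ccccc4)cc(OCc4ccccc4)c3C[C@H]2OCc2ccccc2)c(OCc2ccccc2)c1OCc1ccccc1 | intermediate
34 | 3,4,5-tris(benzyloxy)benzoic acid | OC(=O)c1cc(OCc2ccccc2)c(OCc2ccccc2)c(OCc2ccccc2)c1 | starting material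
35 | (2R)-3-[2,4-bis(benzyloxy)-6-(methoxymethoxy)phenyl]-1-[methoxy(methyl)amino]-1-oxopropan-2-yl 3,4,5-tris(benzyloxy)benzoate | CON(C)C(=O)[C@H](OC(=O)c1cc(OCc2ccccc2)c(OCc2ccccc2)c(OCc2ccccc2)c1)Cc1c(OCOC)cc(OCc2ccccc2)cc1OCc1ccccc1 | intermediate
36 | (2R)-1-[2,4-bis(benzyloxy)-6-(methoxymethoxy)phenyl]-3-oxopent-4-yn-2-yl 3,4,5-tris(benzyloxy)benzoate | C#CC(=O)[C@H](OC(=O)c1cc(OCc2ccccc2)c(OCc2ccccc2)c(OCc2ccccc2)c1)Cc1c(OCOC)cc(OCc2ccccc2)cc1OCc1ccccc1 | intermediate
37 | 5,6-bis(benzyloxy)-7-[(2S,3R)-3,5,7-tris(benzyloxy)chroman-2-yl]isochromenylium-4-olate (2-benzopyrylium-4-olate) | [O-]c1c[o+]cc2cc([C@@H]3Oc4cc(OCc5ccccc5)cc(OCc5ccccc5)c4C[C@H]3OCc3ccccc3)c(OCc3ccccc3)c(OCc3ccccc3)c12 | intermediate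
38 | (2R)-1-[2,4-bis(benzyloxy)-6-(methoxymethoxy)phenyl]-3-{3,4-bis(benzyloxy)-5-oxo-2-[(2S,3R)-3,5,7-tris(benzyloxy)chroman-2-yl]-6,9-dihydro-5H-6,9-epoxybenzo[7]annulen-8-yl}-3-oxopropan-2-yl 3,4,5-tris(benzyloxy)benzoate (bridgehead centres unspecified) | O=C1c2c(OCc3ccccc3)c(OCc3ccccc3)c([C@@H]3Oc4cc(OCc5ccccc5)cc(OCc5ccccc5)c4C[C@H]3OCc3ccccc3)cc2C2OC1C=C2C(=O)[C@H](OC(=O)c1cc(OCc2ccccc2)c(OCc2ccccc2)c(OCc2ccccc2)c1)Cc1c(OCOC)cc(OCc2ccccc2)cc1OCc1ccccc1 | intermediate
39 | (2R)-1-[2,4-bis(benzyloxy)-6-hydroxyphenyl]-3-{3,4-bis(benzyloxy)-6-hydroxy-5-oxo-2-[(2S,3R)-3,5,7-tris(benzyloxy)chroman-2-yl]-5H-benzo[7]annulen-8-yl}-3-oxopropan-2-yl 3,4,5-tris(benzyloxy)benzoate | O=C([C@H](OC(=O)c1cc(OCc2ccccc2)c(OCc2ccccc2)c(OCc2ccccc2)c1)Cc1c(O)cc(OCc2ccccc2)cc1OCc1ccccc1)c1cc(O)c(=O)c2c(OCc3ccccc3)c(OCc3ccccc3)c([C@@H]3Oc4cc(OCc5ccccc5)cc(OCc5ccccc5)c4C[C@H]3OCc3ccccc3)cc2c1 | intermediate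
40 | (3R)-5,7-bis(benzyloxy)-2-hydroxy-2-{3,4-bis(benzyloxy)-6-hydroxy-5-oxo-2-[(2S,3R)-3,5,7-tris(benzyloxy)chroman-2-yl]-5H-benzo[7]annulen-8-yl}chroman-3-yl 3,4,5-tris(benzyloxy)benzoate (hemiketal centre unspecified) | OC1(Oc2cc(OCc3ccccc3)cc(OCc3ccccc3)c2C[C@H]1OC(=O)c1cc(OCc2ccccc2)c(OCc2ccccc2)c(OCc2ccccc2)c1)c1cc(O)c(=O)c2c(OCc3ccccc3)c(OCc3ccccc3)c([C@@H]3Oc4cc(OCc5ccccc5)cc(OCc5ccccc5)c4C[C@H]3OCc3ccccc3)cc2c1 | intermediate
41 | (2R,3R)-5,7-bis(benzyloxy)-2-{3,4-bis(benzyloxy)-6-hydroxy-5-oxo-2-[(2S,3R)-3,5,7-tris(benzyloxy)chroman-2-yl]-5H-benzo[7]annulen-8-yl}chroman-3-yl 3,4,5-tris(benzyloxy)benzoate | O=C(O[C@@H]1Cc2c(OCc3ccccc3)cc(OCc3ccccc3)cc2O[C@@H]1c1cc(O)c(=O)c2c(OCc3ccccc3)c(OCc3ccccc3)c([C@@H]3Oc4cc(OCc5ccccc5)cc(OCc5ccccc5)c4C[C@H]3OCc3ccccc3)cc2c1)c1cc(OCc2ccccc2)c(OCc2ccccc2)c(OCc2ccccc2)c1 | intermediate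
42 | (2R,3R)-5,7-dihydroxy-2-{3,4,6-trihydroxy-5-oxo-2-[(2S,3R)-3,5,7-trihydroxychroman-2-yl]-5H-benzo[7]annulen-8-yl}chroman-3-yl 3,4,5-trihydroxybenzoate | O=C(O[C@@H]1Cc2c(O)cc(O)cc2O[C@@H]1c1cc(O)c(=O)c2c(O)c(O)c([C@@H]3Oc4cc(O)cc(O)c4C[C@H]3O)cc2c1)c1cc(O)c(O)c(O)c1 | target

**Step count and risks**

Total step count: 24. Longest linear sequence: 21 steps (steps 1–13, 15–18, 21–24).

Steps most likely to fail:

1. Step 15. The diene may be lost by hydrolysis, may add to the ynone only once (conjugate addition without ring closure), or may react slowly because both internal diene carbons are substituted. The fallback builds the ring in two ionic stages and sets out from ester 18. LiN(i-Pr)2 and t-BuMe2SiCl give the ethyl silyl ketene acetal diene F1. A vinylogous Mukaiyama–Michael addition of F1 through its CH2 terminus to ynone 25 (LiClO4 in ether) gives the open-chain keto ester F2. LiN(SiMe3)2 then removes a proton from the doubly allylic CH2 of F2, the dienolate closes onto the ester (Dieckmann-type condensation) with loss of ethanol, and tautomerisation returns to phenol 28.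

2. Step 21. The carbenoid may be diverted before the ylide forms (attack by the neighbouring benzyl ether oxygen followed by benzyl shift, or carbene dimerisation), or the dipole may add in the wrong orientation. The fallback generates the same ylide without a carbenoid and sets out from ketone 29. Hydroxylation of its lithium enolate with 2-(phenylsulfonyl)-3-phenyloxaziridine gives the hydroxy ketone F3. PPTS closes F3 onto the neighbouring acetal, with loss of ethanol, to the 1-ethoxyisochroman-4-one F4. Heating F4 with ynone 36 and a trace of TsOH in toluene expels a second ethanol to give ylide 37, which is trapped to return to cycloadduct 38.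

3. Step 23. Hydride delivery may show poor facial selectivity, or the oxocarbenium ion may lose the C3 proton and so erode the C3 stereocentre. The fallback closes the ring by substitution and sets out from keto phenol 39. Zn(BH4)2 reduces the ketone under chelation control (zinc bridging the ketone and the α-acyloxy oxygen) to the 1,2-anti alcohol F5. An intramolecular Mitsunobu etherification (PPh3, diisopropyl azodicarboxylate) then displaces the benzylic hydroxyl by the phenol with inversion and returns to the 2,3-cis flavan 41.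

Further compounds
F1 | step 15 | 2-(benzyloxy)-1-ethoxy-1-(tert-butyldimethylsilyloxy)-3-[(2S,3R)-3,5,7-tris(benzyloxy)chroman-2-yl]buta-1,3-diene | C=C([C@@H]1Oc2cc(OCc3ccccc3)cc(OCc3ccccc3)c2C[C@H]1OCc1ccccc1)C(OCc1ccccc1)=C(OCC)O[Si](C)(C)C(C)(C)C
F2 | step 15 | ethyl 2-(benzyloxy)-5-(diethoxymethyl)-7-oxo-3-[(2S,3R)-3,5,7-tris(benzyloxy)chroman-2-yl]octa-2,5-dienoate | CCOC(=O)C(OCc1ccccc1)=C(CC(=CC(C)=O)C(OCC)OCC)[C@@H]1Oc2cc(OCc3ccccc3)cc(OCc3ccccc3)c2C[C@H]1OCc1ccccc1
F3 | step 21 | 1-{2,3-bis(benzyloxy)-6-(diethoxymethyl)-4-[(2S,3R)-3,5,7-tris(benzyloxy)chroman-2-yl]phenyl}-2-hydroxyethan-1-one | OCC(=O)c1c(C(OCC)OCC)cc([C@@H]2Oc3cc(OCc4ccccc4)cc(OCc4ccccc4)c3C[C@H]2OCc2ccccc2)c(OCc2ccccc2)c1OCc1ccccc1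
F4 | step 21 | 5,6-bis(benzyloxy)-1-ethoxy-7-[(2S,3R)-3,5,7-tris(benzyloxy)chroman-2-yl]isochroman-4-one | CCOC1OCC(=O)c2c(OCc3ccccc3)c(OCc3ccccc3)c([C@@H]3Oc4cc(OCc5ccccc5)cc(OCc5ccccc5)c4C[C@H]3OCc3ccccc3)cc12
F5 | step 23 | (1S,2R)-3-[2,4-bis(benzyloxy)-6-hydroxyphenyl]-1-{3,4-bis(benzyloxy)-6-hydroxy-5-oxo-2-[(2S,3R)-3,5,7-tris(benzyloxy)chroman-2-yl]-5H-benzo[7]annulen-8-yl}-1-hydroxypropan-2-yl 3,4,5-tris(benzyloxy)benzoate | O[C@H]([C@H](OC(=O)c1cc(OCc2ccccc2)c(OCc2ccccc2)c(OCc2ccccc2)c1)Cc1c(O)cc(OCc2ccccc2)cc1OCc1ccccc1)c1cc(O)c(=O)c2c(OCc3ccccc3)c(OCc3ccccc3)c([C@@H]3Oc4cc(OCc5ccccc5)cc(OCc5ccccc5)c4C[C@H]3OCc3ccccc3)cc2c1
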